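If you take over the cedar flask, read its peaks as a ledger of G.

| setting | summer | autumn | ash | birch | cedar |
|---|---|---|---|---|---|
| G | 13 mM | 40 mM | 20 mM | 20 mM | 20 mM |
| J | 1 equiv | 1 equiv | 1.00 equiv | 2.00 equiv | 4.00 equiv |
| remark | run made earlier | run made earlier |  |  |  |
| time |  |  | 50 min | 50 min | 50 min |

| run | time / min | D / % | G / % | X / % | E / % |
|---|---|---|---|---|---|
| summer | 2.50 | 15.2 | 81.6 | 2.6 | 0.4 |
| summer | 4.00 | 19.5 | 72.7 | 5.8 | 3.2 |
| summer | 6.00 | 23.7 | 62.5 | 9.5 | 4.8 |
| summer | 8.00 | 24.9 | 54.1 | 12.5 | 8.5 |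
| summer | 12.0 | 25.0 | 42.4 | 18.6 | 12.7 |
| summer | 20.0 | 24.1 | 26.5 | 27.1 | 22.6 |
| summer | 30.0 | 21.7 | 17.4 | 34.4 | 28.6 |
| autumn | 2.50 | 29.7 | 53.9 | 12.5 | 4.0 |
| autumn | 4.00 | 32.4 | 40.3 | 20.7 | 5.6 |
| autumn | 6.00 | 32.6 | 27.0 | 30.0 | 9.7 |
| autumn | 8.00 | 30.5 | 19.5 | 36.2 | 12.0 |
| autumn | 12.0 | 27.7 | 11.8 | 43.1 | 17.7 |
| autumn | 20.0 | 22.5 | 3.3 | 48.2 | 25.6 |
| autumn | 30.0 | 20.0 | 1.1 | 50.8 | 29.7 |

(standard deviation of a reading: 0.5 percentage points)

- which of these there is most of at the end, counted by the G in it, ash (D / G / E / X)
- which of these there is most of at the end, counted by the G in it, birch (D / G / E / X)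
- which of these there is most of at the end, counted by the G in it, cedar (D / G / E / X)
- how much there is at the end of the one of these that leads, in percent of the G charged: ash
- how much there is at the end of the one of these that leads, in percent of the G charged: birch
- how much there is at the end of the one of these that leads, in percent of the G charged: cedar

- in percentages every species weighs as the G in it: one X counts as two

G has two partners. With J it makes D, which closes to E and opens back, and with D it makes X. I take one J spent per D made, so J left is the charge less D, less E, less half of X. X gained per drop in ln J is then twice s·D. The summer run from 6.00 min to 30.0 min reads 0.762. The autumn run from 4.00 min to 12.0 min reads 0.835. So I take the selectivity factor s, the G taken by D per G taken by J at equal amounts of both, as 0.798.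

Autumn at 4.00 min shows E at 5.6% against D at 32.4%, with G down to 40.3%. Cedar holds twice autumn's J, so I let D in cedar climb from nothing to all that isn't X, with a mean of half of that. Then X = s·(charge − X)·ln(J charged / J left), and J left depends on X, so I go round. With J charged at 4.00 times the G, the rounds give 23.0%, 15.4% and 17.7%. They swing, so I commit to the midpoint of the last two, 16.6% X in cedar.

Autumn's E over D reads 1.48 at 30.0 min, up from 1.14 at 20.0 min. So I put E in cedar near 49.9%, more than X.

Leave the J charge alone: with J as charged, before any is spent, the split s·D/J at equal D in cedar is a quarter of ash's.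

The forecast gives X at 46% in ash, E at 47% in birch and E at 56% in cedar, above my figure for E, and holds that “X hardly changes once G is gone”.

Cedar ends with E at 53.8%, ash with X at 45.6%, birch with E at 46.0%.

    D ⇌ E (K = 1.80, k = 0.00110 s⁻¹)
    G + J → D (k = 0.110 M⁻¹ s⁻¹)
    G + D → X (k = 0.0820 M⁻¹ s⁻¹)

Left ten times as long, cedar still holds X at 15.7%. Its J left, 77% of its charge, puts s to use again: X comes to 17.3% by the rule, and cedar holds 15.7%. Birch has G at 0.0068% and J left at 57% of its charge, so the same s gives X at 31.0%, and birch holds 27.6%.

(The readings are calculated on assumed constants.)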